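**Retrosynthetic overview**
1. Bought: acetovanillone 1, methyl (R)-2-hydroxybut-3-enoate 2 (the only source of chirality) and 4-bromo-2,6-dimethoxyphenol 3. Both benzene rings are bought; only the dihydrofuran ring is made.
2. Last cut, C2–aryl: light-driven decarboxylative arylation of a 2,3-dihydrobenzofuran-2-carboxylic acid with the acetate of 3. The C3 hydroxymethyl group directs the aryl group trans.
3. Cut before, C3–C3a (closes the dihydrofuran ring): photochemical 5-exo aryl-radical cyclization of the o-iodoaryl ether of 2 with O2 capture, which also brings in the CH2OH oxygen. The ester-bearing C2 center directs C3 trans.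
4. First cut, C2–O: Mitsunobu inversion joining 2 to 5-iodinated 1.
5. Stereochemical relay: bought C2 center → C3 (cyclization) → C2 re-set when CO2H is exchanged for the aryl group.

Assumption: 2 is bought as the single (R) enantiomer (resolved methyl vinylglycolate).

**Step 1**
Reactants: 1 acetovanillone (1-(4-hydroxy-3-methoxyphenyl)ethan-1-one)
Product: 4 5-iodoacetovanillone (1-(4-hydroxy-3-iodo-5-methoxyphenyl)ethan-1-one)
Conditions: NIS (1.05 equiv), TsOH·H2O (10 mol %), MeCN, 0 °C to rt
Reagents that add atoms: N-iodosuccinimide, O=C1CCC(=O)N1I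
Why: Electrophilic aromatic iodination; the free phenol directs to its only open ortho position, the para position being blocked by the acetyl group.

**Step 2**
Reactants: 4 5-iodoacetovanillone; 2 methyl (R)-2-hydroxybut-3-enoate
Product: 5 methyl (S)-2-(4-acetyl-2-iodo-6-methoxyphenoxy)but-3-enoate
Conditions: PPh3 (1.3 equiv), DIAD (1.3 equiv), THF, 0 °C to rt
Reagents that add atoms: none
Why: Mitsunobu etherification; the acidic iodophenol displaces the oxyphosphonium of 2 by SN2 with inversion, so the bought (R) carbinol becomes the (S) aryl ether that will be C2.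

**Step 3**
Reactants: 5 methyl (S)-2-(4-acetyl-2-iodo-6-methoxyphenoxy)but-3-enoate
Product: 7 methyl (2S,3R)-5-acetyl-3-(hydroxymethyl)-7-methoxy-2,3-dihydro-1-benzofuran-2-carboxylate (trans), via hydroperoxide 6 (not isolated)
Conditions: O2 (1 atm), 1,4-cyclohexadiene (5 equiv), NaHCO3 (2 equiv), MeCN (0.02 M), 365 nm LEDs, −20 °C; then PPh3 (1.2 equiv), 0 °C to rt, dark
Reagents that add atoms: dioxygen, O=O
Why: Proposed new method: excitation of the aryl ketone chromophore of 5 gives a triplet that cleaves the weak aryl–iodine bond with no added catalyst; the aryl radical closes 5-exo onto the vinyl group (about 10^9 s^-1, far faster than its own capture by O2) and the resulting primary radical is trapped by O2; the peroxyl radical takes a hydrogen atom from 1,4-cyclohexadiene, which also converts iodine atoms to hydrogen iodide (buffered by NaHCO3), and PPh3 reduces hydroperoxide 6 to the alcohol without forming alkoxy radicals; C3 is set trans to the C2 ester through a chair-like transition state with the ester pseudo-equatorial (expected about 5:1), and the minor cis isomer, which has the wrong C3 configuration, lactonizes and is removed by chromatography so that enantiopurity is kept; the closest known reaction types are the photolytic or tin-hydride 5-exo aryl-radical cyclization of o-halophenyl allyl ethers and the tin hydride/O2 oxygen-trapping radical cyclization.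

**Step 4**
Reactants: 7 methyl (2S,3R)-5-acetyl-3-(hydroxymethyl)-7-methoxy-2,3-dihydro-1-benzofuran-2-carboxylate
Product: 8 (2S,3R)-5-acetyl-3-(hydroxymethyl)-7-methoxy-2,3-dihydro-1-benzofuran-2-carboxylic acid
Conditions: LiOH·H2O (1.5 equiv), THF/H2O 3:1, 0 °C; then 1 M HCl to pH 3
Reagents that add atoms: lithium hydroxide, [Li+].[OH-]
Why: Saponification of an activated α-aryloxy ester; C3 is not acidic and stays untouched, the trans hydroxy acid cannot lactonize, and any C2 epimerization is harmless because C2 is re-set in step 6.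

**Step 5**
Reactants: 3 4-bromo-2,6-dimethoxyphenol
Product: 9 4-bromo-2,6-dimethoxyphenyl acetate
Conditions: Ac2O (1.5 equiv), DMAP (5 mol %), pyridine, rt
Reagents that add atoms: acetic anhydride, CC(=O)OC(C)=O
Why: DMAP-catalysed O-acetylation; masking the phenol keeps the aryl bromide from becoming an electron-rich phenoxide and protects the product phenol from oxidation in step 6.

**Step 6**
Reactants: 8 (2S,3R)-5-acetyl-3-(hydroxymethyl)-7-methoxy-2,3-dihydro-1-benzofuran-2-carboxylic acid; 9 4-bromo-2,6-dimethoxyphenyl acetate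
Product: 11 1-[(2S,3R)-2-(4-hydroxy-3,5-dimethoxyphenyl)-3-(hydroxymethyl)-7-methoxy-2,3-dihydro-1-benzofuran-5-yl]ethan-1-one (target), via aryl acetate 10 (not isolated)
Conditions: Ir[dF(CF3)ppy]2(dtbbpy)PF6 (2 mol %), NiCl2(dme) (10 mol %), dtbbpy (15 mol %), Cs2CO3 (0.55 equiv), DMF, 450 nm LEDs, 25 °C; then K2CO3 (0.2 equiv), MeOH, 0 °C
Reagents that add atoms: none
Why: Metallaphotoredox decarboxylative arylation; the excited iridium photocatalyst oxidizes the carboxylate, loss of CO2 gives a planar α-oxy radical at C2, and the aryl nickel species formed from 9 captures it and couples on the face away from the C3 hydroxymethyl group, setting C2 trans (2S) under control of C3; base-catalysed methanolysis then frees the phenol.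

**Compound list**
1 | acetovanillone, 1-(4-hydroxy-3-methoxyphenyl)ethan-1-one | CC(=O)c1ccc(O)c(OC)c1 | starting material
2 | methyl (R)-2-hydroxybut-3-enoate | C=C[C@@H](O)C(=O)OC | starting material
3 | 4-bromo-2,6-dimethoxyphenol | COc1cc(Br)cc(OC)c1O | starting material
4 | 1-(4-hydroxy-3-iodo-5-methoxyphenyl)ethan-1-one | CC(=O)c1cc(I)c(O)c(OC)c1 | intermediate
5 | methyl (S)-2-(4-acetyl-2-iodo-6-methoxyphenoxy)but-3-enoate | C=C[C@H](Oc1c(I)cc(C(C)=O)cc1OC)C(=O)OC | intermediate
6 | methyl (2S,3R)-5-acetyl-3-(hydroperoxymethyl)-7-methoxy-2,3-dihydro-1-benzofuran-2-carboxylate | COC(=O)[C@H]1Oc2c(OC)cc(C(C)=O)cc2[C@@H]1COO | intermediate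
7 | methyl (2S,3R)-5-acetyl-3-(hydroxymethyl)-7-methoxy-2,3-dihydro-1-benzofuran-2-carboxylate | COC(=O)[C@H]1Oc2c(OC)cc(C(C)=O)cc2[C@@H]1CO | intermediate
8 | (2S,3R)-5-acetyl-3-(hydroxymethyl)-7-methoxy-2,3-dihydro-1-benzofuran-2-carboxylic acid | OC(=O)[C@H]1Oc2c(OC)cc(C(C)=O)cc2[C@@H]1CO | intermediate
9 | 4-bromo-2,6-dimethoxyphenyl acetate | COc1cc(Br)cc(OC)c1OC(C)=O | intermediate
10 | 4-[(2S,3R)-5-acetyl-3-(hydroxymethyl)-7-methoxy-2,3-dihydro-1-benzofuran-2-yl]-2,6-dimethoxyphenyl acetate | COc1cc([C@H]2Oc3c(OC)cc(C(C)=O)cc3[C@@H]2CO)cc(OC)c1OC(C)=O | intermediate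
11 | 1-[(2S,3R)-2-(4-hydroxy-3,5-dimethoxyphenyl)-3-(hydroxymethyl)-7-methoxy-2,3-dihydro-1-benzofuran-5-yl]ethan-1-one | COc1cc([C@H]2Oc3c(OC)cc(C(C)=O)cc3[C@@H]2CO)cc(OC)c1O | target

**Step count and risks**
Total: 6 steps. Longest linear sequence: 5 steps (steps 1, 2, 3, 4, 6); step 5 is a one-step side branch.

The three steps most likely to fail are steps 2, 3 and 6.

Step 2 (Mitsunobu on an allylic α-hydroxy ester). The risks are SN2' attack giving the 4-aryloxycrotonate and drift of the double bond into conjugation with loss of the stereocenter. The fallback sets out from 4 and avoids any allylic system while the C–O bond is made. Mitsunobu reaction (PPh3, DIAD) of 4 with bought (R)-α-hydroxy-γ-butyrolactone (O[C@@H]1CCOC1=O) gives, with inversion, (S)-3-(4-acetyl-2-iodo-6-methoxyphenoxy)oxolan-2-one F1. Sodium benzeneselenolate (from (PhSe)2 and NaH, DMF, 90 °C, dark) opens the lactone at its O–CH2 carbon to (S)-2-(4-acetyl-2-iodo-6-methoxyphenoxy)-4-(phenylselanyl)butanoic acid F2 (as its sodium salt). MeI in the same flask gives methyl (S)-2-(4-acetyl-2-iodo-6-methoxyphenoxy)-4-(phenylselanyl)butanoate F3. NaIO4 oxidation gives the selenoxide methyl (2S)-2-(4-acetyl-2-iodo-6-methoxyphenoxy)-4-(phenylseleninyl)butanoate F4, whose syn-elimination at 40 °C forms the vinyl group. The fallback comes back to the route at 5.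

Step 3 (the proposed new reaction). The risks are a low quantum yield, iodine build-up that diverts the primary radical to the alkyl iodide, photoreduction of the ketone, and a modest trans:cis ratio. The fallback uses known chemistry and sets out from 5. Blue-LED radical borylation with bis(catecholato)diboron in DMF (aryl radical formation, 5-exo cyclization, borylation of the primary radical) gives methyl (2S,3S)-5-acetyl-3-[(1,3,2-benzodioxaborol-2-yl)methyl]-7-methoxy-2,3-dihydro-1-benzofuran-2-carboxylate F5. This has the same trans geometry; the C3 descriptor changes only because CH2B ranks below the aryl carbon. Oxidation in the same flask with NaBO3·4H2O (THF/H2O) gives the alcohol, and the cis lactone is removed as before. The fallback comes back to the route at 7.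

Step 6 (decarboxylative arylation). The risks are protodecarboxylation, β-hydride elimination to the benzofuran, acetyl transfer from 9, and incomplete trans selectivity. Any cis epimer is removed by chromatography. The fallback sets out from 8 and uses a redox-active ester in place of photochemical carboxylate oxidation. N-hydroxyphthalimide and DIC (CH2Cl2, no DMAP) give 1,3-dioxoisoindolin-2-yl (2S,3R)-5-acetyl-3-(hydroxymethyl)-7-methoxy-2,3-dihydro-1-benzofuran-2-carboxylate F6. Nickel-catalysed reductive cross-electrophile coupling of F6 with 9 (NiBr2(dme), dtbbpy, Zn dust, DMA, rt, no light) gives the trans aryl acetate. The fallback comes back to the route at 10, which is methanolysed to 11 as in step 6.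

**Further compounds**
F1 | step 2 | (S)-3-(4-acetyl-2-iodo-6-methoxyphenoxy)oxolan-2-one | CC(=O)c1cc(I)c(O[C@H]2CCOC2=O)c(OC)c1
F2 | step 2 | (S)-2-(4-acetyl-2-iodo-6-methoxyphenoxy)-4-(phenylselanyl)butanoic acid | OC(=O)[C@H](CC[Se]c1ccccc1)Oc1c(I)cc(C(C)=O)cc1OC
F3 | step 2 | methyl (S)-2-(4-acetyl-2-iodo-6-methoxyphenoxy)-4-(phenylselanyl)butanoate | COC(=O)[C@H](CC[Se]c1ccccc1)Oc1c(I)cc(C(C)=O)cc1OC
F4 | step 2 | methyl (2S)-2-(4-acetyl-2-iodo-6-methoxyphenoxy)-4-(phenylseleninyl)butanoate | COC(=O)[C@H](CC[Se](=O)c1ccccc1)Oc1c(I)cc(C(C)=O)cc1OC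
F5 | step 3 | methyl (2S,3S)-5-acetyl-3-[(1,3,2-benzodioxaborol-2-yl)methyl]-7-methoxy-2,3-dihydro-1-benzofuran-2-carboxylate | COC(=O)[C@H]1Oc2c(OC)cc(C(C)=O)cc2[C@@H]1CB1Oc2ccccc2O1
F6 | step 6 | 1,3-dioxoisoindolin-2-yl (2S,3R)-5-acetyl-3-(hydroxymethyl)-7-methoxy-2,3-dihydro-1-benzofuran-2-carboxylate | O=C(ON1C(=O)c2ccccc2C1=O)[C@H]1Oc2c(OC)cc(C(C)=O)cc2[C@@H]1CO
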